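## Retrosynthetic overview
1. The last C–C bond made is C8‑CH2 to the stereocentre. Ring A of the finished flavone is dearomatised to an O‑silylated ortho‑quinone methide. The γ‑carbon of a (Z)‑allylsilane attacks it inside a chiral ion pair, which creates the CH2–CH bond, the (R) centre and the isopropenyl group in one event.
2. The quinone methide precursor (8‑CH2OMe flavone) comes from C8‑selective aminomethylation of 5,7,2',4'‑tetrahydroxyflavone.
3. The flavone comes from threefold‑symmetric phloroglucinol and an aroylacetate by one thermal pyrone annulation, followed by O‑demethylation.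
4. The allylsilane already carries the tertiary carbinol. It comes from sulcatone by cycloisomerisation to a dihydropyran, then nickel‑catalysed C–O/Me3SiCH2MgCl coupling with retention.
5. Ring order: rings A and B are bought, ring C (the pyranone) is the only ring built (step 1), and no ring is formed afterwards.

Assumption: the sense of induction of the chiral acid in step 6 cannot be predicted, so the first run settles the choice of enantiomer (product checked by chiral HPLC and CD).

## Route

Step 1
Reactants: 1 phloroglucinol; 2 ethyl 3-(2,4-dimethoxyphenyl)-3-oxopropanoate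
Product: 4 5,7-dihydroxy-2-(2,4-dimethoxyphenyl)-4H-chromen-4-one, via aryl diketone 3 (not isolated)
Conditions: neat melt (1:2 = 1:1.3), 240 °C, N2 sweep, 30–45 min; recrystallise from MeOH
Reagents that add atoms: none
Why: Mentzer pyrone synthesis, in which the keto ester C‑acylates phloroglucinol thermally and cyclodehydration closes ring C; the three equivalent C–H positions allow only one flavone, and the acid‑free melt avoids the Pechmann coumarin.

Step 2
Reactants: 4 5,7-dihydroxy-2-(2,4-dimethoxyphenyl)-4H-chromen-4-one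
Product: 5 5,7-dihydroxy-2-(2,4-dihydroxyphenyl)-4H-chromen-4-one (norartocarpetin)
Conditions: BBr3 (6 equiv), CH2Cl2, −78 → 25 °C, 16 h; ice–water
Reagents that add atoms: none
Why: Lewis‑acid aryl methyl ether cleavage is done now, while no acid‑sensitive alkene or tertiary alcohol is present, and low temperature without water prevents ring C from opening and reclosing.

Step 3
Reactants: 5 5,7-dihydroxy-2-(2,4-dihydroxyphenyl)-4H-chromen-4-one
Product: 9 5,7-dihydroxy-2-(2,4-dihydroxyphenyl)-8-(methoxymethyl)-4H-chromen-4-one, via Mannich base 6 (not isolated), via ammonium iodide 7 (not isolated), via ortho-quinone methide 8 (not isolated)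
Conditions: (i) CH2(NMe2)2 (1.05 equiv), 1,4‑dioxane, 80 °C, 3 h, evaporate; (ii) MeI (1.05 equiv), THF–MeOH 1:1, 0 → 50 °C, 6 h
Reagents that add atoms: bis(dimethylamino)methane CN(C)CN(C)C; methanol CO
Why: Mannich aminomethylation goes to C8 because 7‑OH is the most acidic phenol, 5‑OH is locked in the hydrogen bond to C4=O and ring B is deactivated by conjugation to the pyranone; N‑methylation then lets NMe3 leave, and oxa‑Michael addition of methanol to quinone methide 8 rearomatises to the storable benzylic ether 9.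

Step 4
Reactants: 10 6-methylhept-5-en-2-one (sulcatone)
Product: 11 2,2,6-trimethyl-3,4-dihydro-2H-pyran
Conditions: p‑TsOH·H2O (1 mol %), neat, 140–150 °C bath, slow fractional distillation of the lower‑boiling product
Reagents that add atoms: none
Why: Acid‑catalysed cycloisomerisation, in which the carbonyl oxygen adds in the Markovnikov sense to the protonated trisubstituted alkene and loss of the ring proton gives the endocyclic enol ether; distilling out the more volatile 11 pulls the equilibrium and removes it from the acid.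

Step 5
Reactants: 11 2,2,6-trimethyl-3,4-dihydro-2H-pyran
Product: 13 (5Z)-2,6-dimethyl-7-(trimethylsilyl)hept-5-en-2-ol, via chloromagnesium alkoxide 12 (not isolated)
Conditions: Me3SiCH2MgCl (2.5 equiv), NiCl2(PPh3)2 (5 mol %), toluene–Et2O, 80 °C, 16 h; then H2O
Reagents that add atoms: (trimethylsilyl)methylmagnesium chloride C[Si](C)(C)C[Mg]Cl
Why: Wenkert‑type Kumada coupling of a cyclic enol ether, in which zerovalent nickel inserts into the vinylic C–O bond, the Grignard reagent has no β‑hydrogen, and reductive elimination with retention places CH2SiMe3 cis to the chain (Z) while freeing the tertiary alkoxide.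

Step 6
Reactants: 9 5,7-dihydroxy-2-(2,4-dihydroxyphenyl)-8-(methoxymethyl)-4H-chromen-4-one; 13 (5Z)-2,6-dimethyl-7-(trimethylsilyl)hept-5-en-2-ol
Product: 18 8-[(2R)-5-hydroxy-5-methyl-2-(prop-1-en-2-yl)hexyl]-5,7-dihydroxy-2-(2,4-dihydroxyphenyl)-4H-chromen-4-one, via tetrasilyl ether 14 (not isolated), via silylated allylsilane 15 (not isolated), via O-silyl quinone methide cation 16 (not isolated), via pentasilyl ether 17 (not isolated)
Conditions: (i) 9 (1.0 equiv), 13 (1.5 equiv), CF3C(O)N(Me)SiMe3 (7 equiv), MeCN, 60 °C, 2 h, volatiles off, toluene chase under high vacuum; (ii) HN[P(=NSO2CF3)(O2C20H10Ar2)]2, Ar = 3,5‑(CF3)2C6H3 (imidodiphosphorimidate on two homochiral 3,3'‑diaryl‑BINOL units, 5 mol %, the enantiomer that delivers the (R) product), toluene, −40 °C, 48 h; (iii) MeOH, citric acid (10 mol %), 0 → 23 °C, 2 h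
Reagents that add atoms: none
Why: Proposed new method: silylium‑based counteranion‑directed Hosomi–Sakurai benzylation, in which the silylated chiral acid abstracts the methoxy group of 14 so that ring A gives up its aromaticity and the O‑silylated ortho‑quinone methide 16 sits as a contact ion pair in the chiral pocket; the geometrically pure (Z)‑allylsilane 15 attacks the exocyclic CH2 with its γ‑carbon (anti SE2', Si face of C5), the β‑silyl cation returns Me3Si+ to the anion, ring A rearomatises, and the (R) centre and the isopropenyl group form together; the closest known reaction types are the imidodiphosphorimidate‑catalysed Hosomi–Sakurai allylation of aldehydes and the same catalysts' aminomethylation of prochiral silyl ketene acetals with an unsubstituted CH2=N+ electrophile, where the stereocentre is likewise set on the nucleophile; the transient Me3Si ethers keep the medium aprotic (no protodesilylation) and are removed by methanol without touching the stereocentre.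

## Compound list
1 | phloroglucinol | Oc1cc(O)cc(O)c1 | starting material
2 | ethyl 3-(2,4-dimethoxyphenyl)-3-oxopropanoate | CCOC(=O)CC(=O)c1ccc(OC)cc1OC | starting material
3 | 1-(2,4-dimethoxyphenyl)-3-(2,4,6-trihydroxyphenyl)propane-1,3-dione | COc1ccc(C(=O)CC(=O)c2c(O)cc(O)cc2O)c(OC)c1 | intermediate
4 | 5,7-dihydroxy-2-(2,4-dimethoxyphenyl)-4H-chromen-4-one | COc1ccc(-c2cc(=O)c3c(O)cc(O)cc3o2)c(OC)c1 | intermediate
5 | 5,7-dihydroxy-2-(2,4-dihydroxyphenyl)-4H-chromen-4-one | O=c1cc(-c2ccc(O)cc2O)oc2cc(O)cc(O)c12 | intermediate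
6 | 8-[(dimethylamino)methyl]-5,7-dihydroxy-2-(2,4-dihydroxyphenyl)-4H-chromen-4-one | CN(C)Cc1c(O)cc(O)c2c(=O)cc(-c3ccc(O)cc3O)oc12 | intermediate
7 | [5,7-dihydroxy-2-(2,4-dihydroxyphenyl)-4-oxo-4H-chromen-8-yl]methyl(trimethyl)ammonium iodide | C[N+](C)(C)Cc1c(O)cc(O)c2c(=O)cc(-c3ccc(O)cc3O)oc12.[I-] | intermediate
8 | 2-(2,4-dihydroxyphenyl)-5-hydroxy-8-methylidene-4H-chromene-4,7(8H)-dione (ortho-quinone methide, ring A dearomatised) | C=C1C(=O)C=C(O)C2=C1OC(c1ccc(O)cc1O)=CC2=O | intermediate
9 | 5,7-dihydroxy-2-(2,4-dihydroxyphenyl)-8-(methoxymethyl)-4H-chromen-4-one | COCc1c(O)cc(O)c2c(=O)cc(-c3ccc(O)cc3O)oc12 | intermediate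
10 | 6-methylhept-5-en-2-one | CC(=O)CCC=C(C)C | starting material
11 | 2,2,6-trimethyl-3,4-dihydro-2H-pyran | CC1=CCCC(C)(C)O1 | intermediate
12 | chloromagnesium (5Z)-2,6-dimethyl-7-(trimethylsilyl)hept-5-en-2-olate | C[Si](C)(C)C/C(C)=C\CCC(C)(C)O[Mg]Cl | intermediate
13 | (5Z)-2,6-dimethyl-7-(trimethylsilyl)hept-5-en-2-ol | C[Si](C)(C)C/C(C)=C\CCC(C)(C)O | intermediate
14 | 8-(methoxymethyl)-5,7-bis(trimethylsilyloxy)-2-[2,4-bis(trimethylsilyloxy)phenyl]-4H-chromen-4-one | COCc1c(O[Si](C)(C)C)cc(O[Si](C)(C)C)c2c(=O)cc(-c3ccc(O[Si](C)(C)C)cc3O[Si](C)(C)C)oc12 | intermediate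
15 | [(5Z)-2,6-dimethyl-7-(trimethylsilyl)hept-5-en-2-yl]oxy(trimethyl)silane | C[Si](C)(C)C/C(C)=C\CCC(C)(C)O[Si](C)(C)C | intermediate
16 | O7-trimethylsilylated 8-methylidene ortho-quinone methide cation of 14 (ring A dearomatised, paired with the chiral imidodiphosphorimidate anion) | C=C1C(=[O+][Si](C)(C)C)C=C(O[Si](C)(C)C)C2=C1OC(c1ccc(O[Si](C)(C)C)cc1O[Si](C)(C)C)=CC2=O | intermediate
17 | 8-[(2R)-5-methyl-2-(prop-1-en-2-yl)-5-(trimethylsilyloxy)hexyl]-5,7-bis(trimethylsilyloxy)-2-[2,4-bis(trimethylsilyloxy)phenyl]-4H-chromen-4-one | C=C(C)[C@H](CCC(C)(C)O[Si](C)(C)C)Cc1c(O[Si](C)(C)C)cc(O[Si](C)(C)C)c2c(=O)cc(-c3ccc(O[Si](C)(C)C)cc3O[Si](C)(C)C)oc12 | intermediate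
18 | 8-[(2R)-5-hydroxy-5-methyl-2-(prop-1-en-2-yl)hexyl]-5,7-dihydroxy-2-(2,4-dihydroxyphenyl)-4H-chromen-4-one | C=C(C)[C@H](CCC(C)(C)O)Cc1c(O)cc(O)c2c(=O)cc(-c3ccc(O)cc3O)oc12 | target

## Step count and risks
Total steps: 6. Longest linear sequence: 4 (steps 1, 2, 3, 6). The side branch is steps 4, 5, 6.

**Step 6.** Ion‑pair control over a primary, highly stabilised benzylic cation is unproven. The basic pyranone carbonyl may also hold the silylium catalyst in an unproductive form, and the large flavone may fit the confined anion poorly.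

The fallback moves the stereo‑defining event to an aldehyde, where catalytic asymmetric Hosomi–Sakurai allylation is established. It sets out from 5 and comes back at 17. Duff formylation (hexamethylenetetramine, AcOH, 100 °C, then aq. HCl) gives 5,7-dihydroxy-2-(2,4-dihydroxyphenyl)-4-oxo-4H-chromene-8-carbaldehyde F1. CF3C(O)N(Me)SiMe3 converts it into its tetrakis(trimethylsilyl) ether F2. The same chiral acid, of whichever handedness delivers the (2S) adduct, adds 15 to the silyl‑activated formyl group to give the homoallylic silyl ether F3. The isopropenyl‑bearing carbon of F3 has the spatial arrangement of 18, and the carbinol carbon is irrelevant because it is erased. Et3SiH with catalytic Me3SiOTf in CH2Cl2 at −78 °C then removes the benzylic silyloxy group by ionic hydrogenation to give 17.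

**Step 3.** The risks are C6 against C8 selectivity, competing attack on the free resorcinol ring B, methylene‑bridged dimers, and the poor solubility of the tetraol.

The fallback changes the order of events so that ring B stays masked until the end. It sets out from 4 and comes back at 18. Aminomethylation of 4 gives the Mannich base F4. MeI gives the ammonium iodide F5, and loss of NMe3 gives the ortho-quinone methide F6. Methanol then gives the benzylic methyl ether F7, and silylation gives the bis(trimethylsilyl) ether F8. Coupling with 15 as in step 6 passes through the O-silyl quinone methide cation F9 to the tris(trimethylsilyl) ether F10. Methanolysis gives the 2',4'-di-O-methyl ether F11. The two aryl methyl ethers, activated by the ortho/para pyranone, are then cleaved by SN2 with NaSEt (6 equiv) in DMF at 120 °C. These basic conditions leave the alkene, the tertiary alcohol and the stereocentre alone, and give 18.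

**Step 4.** The risks are competing acid‑induced carbocyclisation or aldol chemistry of sulcatone and oligomerisation of the enol ether.

The fallback separates C–O bond formation from dehydration. It sets out from 10 and comes back at 11. Markovnikov hydration (35 % aq. H2SO4, 20 °C) gives 6-hydroxy-6-methylheptan-2-one F12. This is cyclodehydrated with p‑TsOH·H2O (0.5 mol %) in toluene under Dean–Stark conditions to give 11.

## Further compounds
F1 | step 6 | 5,7-dihydroxy-2-(2,4-dihydroxyphenyl)-4-oxo-4H-chromene-8-carbaldehyde | O=Cc1c(O)cc(O)c2c(=O)cc(-c3ccc(O)cc3O)oc12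
F2 | step 6 | 4-oxo-5,7-bis(trimethylsilyloxy)-2-[2,4-bis(trimethylsilyloxy)phenyl]-4H-chromene-8-carbaldehyde | O=Cc1c(O[Si](C)(C)C)cc(O[Si](C)(C)C)c2c(=O)cc(-c3ccc(O[Si](C)(C)C)cc3O[Si](C)(C)C)oc12
F3 | step 6 | 8-[(2S)-5-methyl-2-(prop-1-en-2-yl)-1,5-bis(trimethylsilyloxy)hexyl]-5,7-bis(trimethylsilyloxy)-2-[2,4-bis(trimethylsilyloxy)phenyl]-4H-chromen-4-one (C1 epimers) | C=C(C)[C@H](CCC(C)(C)O[Si](C)(C)C)C(O[Si](C)(C)C)c1c(O[Si](C)(C)C)cc(O[Si](C)(C)C)c2c(=O)cc(-c3ccc(O[Si](C)(C)C)cc3O[Si](C)(C)C)oc12
F4 | step 3 | 8-[(dimethylamino)methyl]-5,7-dihydroxy-2-(2,4-dimethoxyphenyl)-4H-chromen-4-one | CN(C)Cc1c(O)cc(O)c2c(=O)cc(-c3ccc(OC)cc3OC)oc12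
F5 | step 3 | [5,7-dihydroxy-2-(2,4-dimethoxyphenyl)-4-oxo-4H-chromen-8-yl]methyl(trimethyl)ammonium iodide | C[N+](C)(C)Cc1c(O)cc(O)c2c(=O)cc(-c3ccc(OC)cc3OC)oc12.[I-]
F6 | step 3 | 2-(2,4-dimethoxyphenyl)-5-hydroxy-8-methylidene-4H-chromene-4,7(8H)-dione | C=C1C(=O)C=C(O)C2=C1OC(c1ccc(OC)cc1OC)=CC2=O
F7 | step 3 | 5,7-dihydroxy-2-(2,4-dimethoxyphenyl)-8-(methoxymethyl)-4H-chromen-4-one | COCc1c(O)cc(O)c2c(=O)cc(-c3ccc(OC)cc3OC)oc12
F8 | step 3 | 2-(2,4-dimethoxyphenyl)-8-(methoxymethyl)-5,7-bis(trimethylsilyloxy)-4H-chromen-4-one | COCc1c(O[Si](C)(C)C)cc(O[Si](C)(C)C)c2c(=O)cc(-c3ccc(OC)cc3OC)oc12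
F9 | step 3 | O7-trimethylsilylated 8-methylidene ortho-quinone methide cation of F8 | C=C1C(=[O+][Si](C)(C)C)C=C(O[Si](C)(C)C)C2=C1OC(c1ccc(OC)cc1OC)=CC2=O
F10 | step 3 | 2-(2,4-dimethoxyphenyl)-8-[(2R)-5-methyl-2-(prop-1-en-2-yl)-5-(trimethylsilyloxy)hexyl]-5,7-bis(trimethylsilyloxy)-4H-chromen-4-one | C=C(C)[C@H](CCC(C)(C)O[Si](C)(C)C)Cc1c(O[Si](C)(C)C)cc(O[Si](C)(C)C)c2c(=O)cc(-c3ccc(OC)cc3OC)oc12
F11 | step 3 | 5,7-dihydroxy-8-[(2R)-5-hydroxy-5-methyl-2-(prop-1-en-2-yl)hexyl]-2-(2,4-dimethoxyphenyl)-4H-chromen-4-one | C=C(C)[C@H](CCC(C)(C)O)Cc1c(O)cc(O)c2c(=O)cc(-c3ccc(OC)cc3OC)oc12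
F12 | step 4 | 6-hydroxy-6-methylheptan-2-one | CC(=O)CCCC(C)(C)O
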